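**Retrosynthetic overview**

1. The target, methyl 2-{5-[(8R)-8-butyl-11-oxoundecyl]furan-2-yl}acetate, is cut at the CH2–CH2 bond C6–C7 of the undecyl chain (C1 on the furan). Both carbons are read as the α-CH2 of a carboxylic acid, and the two acids, as N-hydroxyphthalimide esters, are joined with loss of two CO2 by a Ni-electrocatalytic doubly decarboxylative C(sp3)–C(sp3) coupling (two carbons of like polarity, united as radicals).
2. Enabling feature: the only stereocenter, the butyl-bearing C8, is the direct neighbour of C7. In the left-hand acid C7 is therefore Cα and C8 is Cβ, so the carboxyl that is later expelled first makes C8 the β-carbon of an E-enoate, where Cu-catalysed asymmetric conjugate addition of butyl sets the configuration. C6 is an unmarked CH2 of the heptamethylene tether, which is why a traceless activator (CO2) is used on both sides.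
3. Left half: pent-4-enal, acetalisation, cross-metathesis with methyl acrylate, conjugate addition, saponification, redox-active ester. The C11 aldehyde stays a dimethyl acetal until the last step.
4. Right half: no ring is formed anywhere in the route. The furan is bought as 2-bromofuran, alkylated at one α-carbon by Negishi coupling and carboxymethylated at the other, free α-carbon by homolytic substitution, then converted to its redox-active ester.
5. Order: steps 1–5 (left half), 6–9 (right half), 10 (union), 11 (acetal hydrolysis).

Key step: step 10

Assumption: in step 3 the antipode of the Josiphos ligand is the one that delivers butyl to the Si face of C3 of the enoate; it is assigned by correlation on the first run, and both antipodes are commercial.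

**Route**

Step 1
Reactants: 1 pent-4-enal
Product: 2 5,5-dimethoxypent-1-ene
Conditions: HC(OMe)3 (1.2 equiv), MeOH, p-TsOH (cat.), rt; K2CO3 quench, distillation
Reagents that add atoms: trimethyl orthoformate, COC(OC)OC
Why: Acid-catalysed acetalisation with an orthoformate as water scavenger is reliable for unhindered aliphatic aldehydes and masks the future C11 aldehyde against the Grignard reagent and the basic steps that follow.

Step 2
Reactants: 2 5,5-dimethoxypent-1-ene; 3 methyl acrylate (3 equiv)
Product: 4 methyl (2E)-6,6-dimethoxyhex-2-enoate
Conditions: second-generation Ru–NHC isopropoxybenzylidene metathesis catalyst (2 mol%), CH2Cl2, 40 °C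
Reagents that add atoms: none
Why: Olefin cross-metathesis of a terminal alkene with excess acrylate should give the E-enoate selectively with loss of ethene, and the acetal is inert to the Ru carbene.

Step 3
Reactants: 4 methyl (2E)-6,6-dimethoxyhex-2-enoate
Product: 5 methyl (3S)-3-butyl-6,6-dimethoxyhexanoate
Conditions: n-BuMgBr (1.2 equiv, Et2O), CuBr·SMe2 (5 mol%), Josiphos ligand (1-[2-(diphenylphosphino)ferrocenyl]ethyldicyclohexylphosphine, 6 mol%, antipode as in the assumption), t-BuOMe, −75 °C; MeOH, then aq. NH4Cl
Reagents that add atoms: n-butylmagnesium bromide, CCCC[Mg]Br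
Why: Cu-catalysed asymmetric conjugate addition of a linear Grignard reagent to a β-alkyl E-enoate is closely precedented; the chiral Cu–diphosphine complex differentiates the faces of the β-carbon, and delivery of butyl to the Si face of C3 should set the 3S center, which becomes C8 (R) of the target, while the low temperature suppresses 1,2-addition.

Step 4
Reactants: 5 methyl (3S)-3-butyl-6,6-dimethoxyhexanoate
Product: 6 (3S)-3-butyl-6,6-dimethoxyhexanoic acid
Conditions: LiOH·H2O (2 equiv), THF/MeOH/H2O, rt; cold dilute HCl to pH 4–5, extraction, used promptly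
Reagents that add atoms: lithium hydroxide, [Li+].[OH-]
Why: Saponification of an unhindered methyl ester; the stereocenter is β to the carboxyl and cannot epimerise, and the acetal should survive base and a brief, cold, weakly acidic work-up.

Step 5
Reactants: 6 (3S)-3-butyl-6,6-dimethoxyhexanoic acid
Product: 7 1,3-dioxoisoindolin-2-yl (3S)-3-butyl-6,6-dimethoxyhexanoate
Conditions: N-hydroxyphthalimide (1.1 equiv), DIC (1.1 equiv), DMAP (0.1 equiv), CH2Cl2, 0 °C to rt
Reagents that add atoms: N-hydroxyphthalimide, O=C1c2ccccc2C(=O)N1O
Why: Carbodiimide (Steglich-type) esterification should give the redox-active ester under neutral conditions that leave the acetal and the stereocenter untouched.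

Step 6
Reactants: 8 ethyl 7-bromoheptanoate; 9 2-bromofuran
Product: 11 ethyl 7-(furan-2-yl)heptanoate, via (7-ethoxy-7-oxoheptyl)zinc bromide 10 (not isolated)
Conditions: Zn dust (activated with 1,2-dibromoethane/TMSCl, 1.5 equiv), LiCl, THF, 50 °C; then 9, Pd(OAc)2 (2 mol%), SPhos (4 mol%), THF, rt
Reagents that add atoms: none
Why: LiCl-promoted zinc insertion into the primary bromide followed by Pd-catalysed Negishi sp3–sp2 coupling tolerates the ester and fixes the chain at a furan α-carbon without regiochemical ambiguity.

Step 7
Reactants: 11 ethyl 7-(furan-2-yl)heptanoate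
Product: 12 7-(furan-2-yl)heptanoic acid
Conditions: LiOH·H2O (2 equiv), THF/H2O, rt; cold dilute HCl to pH 4
Reagents that add atoms: lithium hydroxide, [Li+].[OH-]
Why: Saponification frees the chain carboxyl before the second ester is introduced, so that the two carboxyl groups of the right half are differentiated by construction.

Step 8
Reactants: 12 7-(furan-2-yl)heptanoic acid
Product: 13 7-[5-(2-methoxy-2-oxoethyl)furan-2-yl]heptanoic acid
Conditions: methyl iodoacetate (2 equiv), FeSO4·7H2O (0.3 equiv), 30% H2O2 (slow addition), DMSO, rt
Reagents that add atoms: methyl iodoacetate, COC(=O)CI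
Why: Homolytic aromatic substitution (Minisci-type; the Fenton/DMSO system generates methyl radicals that abstract iodine from the iodoacetate) gives the electrophilic methoxycarbonylmethyl radical, which should attack the only free α-position of the electron-rich 2-alkylfuran, and the free acid is inert.

Step 9
Reactants: 13 7-[5-(2-methoxy-2-oxoethyl)furan-2-yl]heptanoic acid
Product: 14 1,3-dioxoisoindolin-2-yl 7-[5-(2-methoxy-2-oxoethyl)furan-2-yl]heptanoate
Conditions: N-hydroxyphthalimide (1.1 equiv), DIC (1.1 equiv), DMAP (0.1 equiv), CH2Cl2, 0 °C to rt
Reagents that add atoms: N-hydroxyphthalimide, O=C1c2ccccc2C(=O)N1O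
Why: Steglich-type esterification of the only free carboxyl; the methyl ester and the furan are unaffected.

Step 10
Reactants: 7 1,3-dioxoisoindolin-2-yl (3S)-3-butyl-6,6-dimethoxyhexanoate (1 equiv); 14 1,3-dioxoisoindolin-2-yl 7-[5-(2-methoxy-2-oxoethyl)furan-2-yl]heptanoate (3 equiv)
Product: 15 methyl 2-{5-[(8R)-8-butyl-11,11-dimethoxyundecyl]furan-2-yl}acetate
Conditions: NiCl2·6H2O (20 mol%), 2,2':6',2''-terpyridine (20 mol%), AgNO3 (0.3 equiv, silver-coated cathode formed in situ), NMP, Mg(+)/RVC(−), constant current, rt
Reagents that add atoms: none
Why: Cathodic reduction, mediated by Ni/terpyridine at the silver-coated cathode with the Mg anode as electron source, transfers one electron to each N-acyloxyphthalimide, which fragments to phthalimide anion, CO2 and a primary alkyl radical (the C7 radical next to the stereocenter from 7, the C6 radical from 14); low-valent Ni captures one radical as an alkyl–Ni species, takes up the second and forms the C6–C7 σ-bond by reductive elimination. The closest known reaction type is the Ni-electrocatalytic doubly decarboxylative C(sp3)–C(sp3) cross-coupling of two redox-active esters, which covers primary–primary unions in long-chain lipids. No ring is closed and no stereocenter is created; the existing center at C8 is β to the radical carbon, carries no activating group and has no pathway to epimerise. The selectivity needed is hetero- over homocoupling of two primary radicals of like polarity: it is secured statistically by the threefold excess of the achiral partner 14, which channels 7 into the cross product, and the two homodimers (a bis-acetal and a bis-ester) differ from 15 in polarity and should separate on silica. Chemoselectivity rests on the reductive regime: the oxidation-prone 2,5-dialkylfuran, the methyl ester with its acidic α-CH2 (no strong base is present) and the acetal all lie outside the potential window in which the redox-active esters are reduced.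

Step 11
Reactants: 15 methyl 2-{5-[(8R)-8-butyl-11,11-dimethoxyundecyl]furan-2-yl}acetate
Product: 16 methyl 2-{5-[(8R)-8-butyl-11-oxoundecyl]furan-2-yl}acetate
Conditions: PPTS (0.2 equiv), THF/H2O 4:1, 45 °C
Reagents that add atoms: water, O
Why: Mild acid-catalysed hydrolysis of the dimethyl acetal should release the aldehyde while the 2,5-dialkylfuran and the methyl ester tolerate the weakly acidic medium, and the stereocenter is γ to the new carbonyl and not epimerisable.

**Compound list**

1 | pent-4-enal | C=CCCC=O | starting material
2 | 5,5-dimethoxypent-1-ene | C=CCCC(OC)OC | intermediate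
3 | methyl acrylate | C=CC(=O)OC | starting material
4 | methyl (2E)-6,6-dimethoxyhex-2-enoate | COC(=O)/C=C/CCC(OC)OC | intermediate
5 | methyl (3S)-3-butyl-6,6-dimethoxyhexanoate | CCCC[C@@H](CCC(OC)OC)CC(=O)OC | intermediate
6 | (3S)-3-butyl-6,6-dimethoxyhexanoic acid | CCCC[C@@H](CCC(OC)OC)CC(=O)O | intermediate
7 | 1,3-dioxoisoindolin-2-yl (3S)-3-butyl-6,6-dimethoxyhexanoate | CCCC[C@@H](CCC(OC)OC)CC(=O)ON1C(=O)c2ccccc2C1=O | intermediate
8 | ethyl 7-bromoheptanoate | CCOC(=O)CCCCCCBr | starting material
9 | 2-bromofuran | Brc1ccco1 | starting material
10 | (7-ethoxy-7-oxoheptyl)zinc bromide | CCOC(=O)CCCCCC[Zn]Br | intermediate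
11 | ethyl 7-(furan-2-yl)heptanoate | CCOC(=O)CCCCCCc1ccco1 | intermediate
12 | 7-(furan-2-yl)heptanoic acid | OC(=O)CCCCCCc1ccco1 | intermediate
13 | 7-[5-(2-methoxy-2-oxoethyl)furan-2-yl]heptanoic acid | OC(=O)CCCCCCc1ccc(CC(=O)OC)o1 | intermediate
14 | 1,3-dioxoisoindolin-2-yl 7-[5-(2-methoxy-2-oxoethyl)furan-2-yl]heptanoate | COC(=O)Cc1ccc(CCCCCCC(=O)ON2C(=O)c3ccccc3C2=O)o1 | intermediate
15 | methyl 2-{5-[(8R)-8-butyl-11,11-dimethoxyundecyl]furan-2-yl}acetate | CCCC[C@@H](CCC(OC)OC)CCCCCCCc1ccc(CC(=O)OC)o1 | intermediate
16 | methyl 2-{5-[(8R)-8-butyl-11-oxoundecyl]furan-2-yl}acetate | CCCC[C@@H](CCC=O)CCCCCCCc1ccc(CC(=O)OC)o1 | target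

**Step count and risks**

Total steps: 11. Longest linear sequence: 7 (steps 1, 2, 3, 4, 5, 10, 11).

Steps most likely to fail:

Step 10. Statistical homocoupling of the two primary radicals, or their premature reduction to the alkanes, may leave too little cross-coupled material. The fallback forms the same bond with conventional polarity and sets out from 7 and 14. Visible-light iododecarboxylation (LiI, cat. PPh3, blue LED, acetone) of 7 should give (4S)-4-(iodomethyl)-1,1-dimethoxyoctane F1. Zinc insertion into F1 (Zn, LiCl, THF, 40 °C) gives [(2S)-2-butyl-5,5-dimethoxypentyl]zinc iodide F2. The same iododecarboxylation of 14 gives methyl 2-[5-(6-iodohexyl)furan-2-yl]acetate F3. Pd-catalysed alkyl–alkyl Negishi coupling of F2 (1.3 equiv) with F3 (Pd2(dba)3, tricyclopentylphosphine, N-methylimidazole, THF/NMP, 80 °C) comes back to the route at 15.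

Step 8. Oxidative degradation of the electron-rich furan by oxygen-centred radicals, or incomplete trapping of the carbon radical, may erode the mass balance. The fallback sets out from 12. Friedel–Crafts alkylation at the free furan α-position with methyl 2-chloro-2-(methylsulfanyl)acetate (SnCl4, CH2Cl2, −20 °C) should give 7-{5-[2-methoxy-1-(methylsulfanyl)-2-oxoethyl]furan-2-yl}heptanoic acid F4, racemic at the sulfur-bearing carbon. Reductive desulfurisation (Zn dust, AcOH) comes back to the route at 13.

Step 3. Insufficient facial discrimination, or competing uncatalysed addition, may give material of low enantiomeric purity that cannot be upgraded later, since the later intermediates are expected to be oils. The fallback replaces catalyst control by auxiliary control and sets out from 4. Saponification (LiOH, THF/H2O) gives (2E)-6,6-dimethoxyhex-2-enoic acid F5. Activation as the mixed pivalic anhydride (PivCl, Et3N, THF, −20 °C) and acylation of lithiated (4R)-4-phenyl-1,3-oxazolidin-2-one gives (4R)-3-[(2E)-6,6-dimethoxyhex-2-enoyl]-4-phenyl-1,3-oxazolidin-2-one F6. Chelation-controlled copper-mediated conjugate addition (n-BuMgBr, CuBr·SMe2, THF, −40 °C), with butyl entering anti to the phenyl group of the s-cis chelated imide, should give (4R)-3-[(3S)-3-butyl-6,6-dimethoxyhexanoyl]-4-phenyl-1,3-oxazolidin-2-one F7. The minor diastereomer is removed by chromatography or crystallisation, and cleavage with LiOH/H2O2 (THF/H2O, 0 °C) comes back to the route at 6.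

**Further compounds**

F1 | step 10 | (4S)-4-(iodomethyl)-1,1-dimethoxyoctane | CCCC[C@@H](CCC(OC)OC)CI
F2 | step 10 | [(2S)-2-butyl-5,5-dimethoxypentyl]zinc iodide | CCCC[C@@H](CCC(OC)OC)C[Zn]I
F3 | step 10 | methyl 2-[5-(6-iodohexyl)furan-2-yl]acetate | COC(=O)Cc1ccc(CCCCCCI)o1
F4 | step 8 | 7-{5-[2-methoxy-1-(methylsulfanyl)-2-oxoethyl]furan-2-yl}heptanoic acid | OC(=O)CCCCCCc1ccc(C(SC)C(=O)OC)o1
F5 | step 3 | (2E)-6,6-dimethoxyhex-2-enoic acid | OC(=O)/C=C/CCC(OC)OC
F6 | step 3 | (4R)-3-[(2E)-6,6-dimethoxyhex-2-enoyl]-4-phenyl-1,3-oxazolidin-2-one | COC(OC)CC/C=C/C(=O)N1C(=O)OC[C@H]1c1ccccc1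
F7 | step 3 | (4R)-3-[(3S)-3-butyl-6,6-dimethoxyhexanoyl]-4-phenyl-1,3-oxazolidin-2-one | CCCC[C@@H](CCC(OC)OC)CC(=O)N1C(=O)OC[C@H]1c1ccccc1
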